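The constants you can read from these runs are first-order ones in E, taken as −d ln c_E/dt, and they say nothing directly about X, since no run changes its charge. So count turnovers and charge each one to X, supposing one X per Q made. This gives the turnover bill, the share of the X charge that the Q made so far has cost:

bill = conversion × c_E / c_X = 30 % × 1.1 M / 1.65 M = 20.0 %

| flask | E | X | G | remark |
|---|---|---|---|---|
| dusk | 1.1 M | 1.65 M | 0.74 mM | run made earlier |
| spring | 1.1 M | 1.65 M | 1.7 mM | run made earlier |
| flask | 1.1 M | 1.65 M | 1.1 mM |  |

| run | time / h | Q / % | E / % |
|---|---|---|---|
| dusk | 0.133 | 7.7 | 92.0 |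
| dusk | 0.333 | 18.1 | 81.8 |
| dusk | 0.667 | 30.4 | 70.0 |
| dusk | 1.00 | 39.5 | 60.1 |
| dusk | 1.33 | 46.1 | 53.7 |
| dusk | 2.00 | 56.0 | 44.3 |
| dusk | 2.50 | 59.7 | 39.8 |
| spring | 0.333 | 37.7 | 62.1 |
| spring | 0.667 | 59.1 | 39.9 |
| spring | 1.00 | 73.0 | 26.6 |
| spring | 1.33 | 81.2 | 18.4 |
| spring | 1.50 | 84.3 | 15.0 |
| spring | 2.00 | 90.7 | 9.6 |
| spring | 2.50 | 93.6 | 6.0 |

(readings scatter by 0.3 percentage points)

- what was read earlier has a scatter of 0.3 percentage points, one standard deviation
- no earlier run changes the charge of X; that part of a forecast is a guess

1. apparent order in X when 30 % of the E are converted (percent change of the rate of making Q for one percent more X charged)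
2. apparent order in G when 30 % of the E are converted (percent change of the rate of making Q for one percent more G charged)

Turn the question round. For an order in X near zero, the slowing in the readings must come from something other than X. The bill allows that reading. In the flask, at the mark of 30 % conversion, 300 turnovers per G would cost 20.0 % of the X. As read from the first and last readings, the dusk run's constant falls from 0.627 /h to 0.214 /h, and the spring run's from 1.43 /h to 0.940 /h. Yet at the last reading spring's bill of 62.4 % is larger than dusk's 39.8 %, and its constant has fallen less. But both runs share one charge of X, so I can't exclude an order near one from them.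

The forecast gives 0.15 in X (range −0.2 to 0.6) and 1.3 in G (range 1.12 to 1.5), reading the slowing as “a roughly fixed loss of active catalyst with time”.

The flask gives 0.89 in X, above that range, and 1.3 in G, as forecast.

    X + G → Z (k = 15.0 /M/min)
    E + Z ⇌ D (K = 0.710 /M, k = 1700 /M/min)
    D → G + Q (k = 110 /min)
    2 X → J (k = 0.00720 /M/min)

At 0.200 h the flask holds Q at 16.8 %, a bill of 11.2 %, yet it has lost 31.1 % of its X, and J already stands at 0.164 M. So X falls by the hour as well as by the turnover, while G, the resting state, is 71.2 % of the catalyst in the flask at that time. Take the reaction of 2 X to J away and the rate at the mark becomes 1.39 times the actual 0.615 M/h, and the order in G, of which this reaction is a part of the reason, goes from 1.3 to 1.0.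

The earlier runs and the new flask are simulated on assumed constants; the scatter is artificial.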